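**Plan**
- Retrosynthesis: the pyran bond O1–C8a is cut together with the C8–O bond of ring A (one aryne event), then the C3–C4 bond (benzylic alkylation of an arylacetyl enolate), then the aryl–CH2 bond of the ring B acetic acid and the C3'–O bond (C–H lithiation of 1,2,4-trimethoxybenzene).
- Enabling feature: ring A carries oxygen on three adjacent carbons (C7, C8, C8a) beside C4a. In a 2-fluoro-4-(methoxymethoxy)benzyl precursor, C8–H lies between C8a–F and C7–OMOM, so lithiation there and loss of LiF give the C8≡C8a aryne. The alkoxide on the C4–C3–C2–O tether can reach only C8a, and the C8–Li left behind is oxygenated.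
- Forward: fragment 1 (benzyl bromide 4, three steps) and fragment 2 (arylacetic acid 15, six steps) are joined by Evans alkylation and reduced to the open-chain alcohol 21. The pyran (ring C) is the last ring formed, by the aryne closure; C8 O-methylation and removal of both MOM groups finish.
- Stereochemistry: the only stereocentre, C3 (S), is set in the alkylation by (4S)-4-benzyl-1,3-oxazolidin-2-one and is not touched afterwards.

Key step: step 13

Assumption: isoflavan numbering is used (O1, C2, C3, C4, C4a, C5 to C8, C8a; primed locants for the 3-aryl ring B); with it the target is the (3S) enantiomer.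

**Route**

Step 1
Reactants: 1 2-fluoro-4-hydroxybenzaldehyde
Product: 2 2-fluoro-4-(methoxymethoxy)benzaldehyde
Conditions: MOMCl, i-Pr2NEt, CH2Cl2, 0 °C → rt
Reagents that add atoms: chloromethyl methyl ether (MOMCl), COCCl
Why: O-alkylation of the acidic para-formyl phenol (MOM protection) installs the group that later acidifies C8–H and leaves under mild acid.

Step 2
Reactants: 2 2-fluoro-4-(methoxymethoxy)benzaldehyde
Product: 3 [2-fluoro-4-(methoxymethoxy)phenyl]methanol
Conditions: NaBH4, MeOH, 0 °C
Reagents that add atoms: none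
Why: Borohydride reduction of the aldehyde should leave the aryl fluoride and the acetal untouched.

Step 3
Reactants: 3 [2-fluoro-4-(methoxymethoxy)phenyl]methanol
Product: 4 1-(bromomethyl)-2-fluoro-4-(methoxymethoxy)benzene
Conditions: CBr4, PPh3, CH2Cl2, 0 °C; used at once
Reagents that add atoms: carbon tetrabromide, BrC(Br)(Br)Br
Why: The Appel reaction converts the benzylic alcohol to the bromide under non-acidic conditions that should preserve the MOM acetal.

Step 4
Reactants: 5 1,2,4-trimethoxybenzene
Product: 7 2,3,6-trimethoxybenzaldehyde, via 2,3,6-trimethoxyphenyllithium 6 (not isolated)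
Conditions: n-BuLi, TMEDA, THF, 0 °C → rt; DMF, −78 °C → rt; H2O
Reagents that add atoms: dimethylformamide (DMF), CN(C)C=O
Why: Directed ortho-metalation by n-BuLi removes the hydrogen between the two methoxy groups (C3 of 5) selectively, and the aryllithium is formylated by DMF.

Step 5
Reactants: 7 2,3,6-trimethoxybenzaldehyde
Product: 8 3-bromo-2,5,6-trimethoxybenzaldehyde
Conditions: NBS, MeCN, 0 °C → rt
Reagents that add atoms: N-bromosuccinimide (NBS), BrN1C(=O)CCC1=O
Why: Electrophilic aromatic bromination should go to C5 of 7 (ortho to the C6 methoxy, para to the C2 methoxy, meta to the formyl group) and not to C4, which is activated by one methoxy group only and lies para to the formyl group.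

Step 6
Reactants: 8 3-bromo-2,5,6-trimethoxybenzaldehyde
Product: 10 3-bromo-2,5,6-trimethoxyphenol, via aryl formate 9 (not isolated)
Conditions: m-CPBA, CH2Cl2, rt; aqueous wash; then K2CO3 (cat.), MeOH, rt
Reagents that add atoms: 3-chloroperbenzoic acid (m-CPBA), OOC(=O)c1cccc(Cl)c1
Why: Baeyer–Villiger oxidation with migration of the electron-rich di-ortho-methoxy aryl group, then methanolysis of the formate, should unveil the phenol flanked by two methoxy groups.

Step 7
Reactants: 10 3-bromo-2,5,6-trimethoxyphenol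
Product: 11 1-bromo-3-(methoxymethoxy)-2,4,5-trimethoxybenzene
Conditions: MOMCl, i-Pr2NEt, CH2Cl2, 0 → 40 °C
Reagents that add atoms: chloromethyl methyl ether (MOMCl), COCCl
Why: O-alkylation (MOM protection) masks the ring B phenol with the same acetal as ring A, so one acid step frees both at the end.

Step 8
Reactants: 11 1-bromo-3-(methoxymethoxy)-2,4,5-trimethoxybenzene; 12 ethyl bromoacetate
Product: 14 ethyl 2-[3-(methoxymethoxy)-2,4,5-trimethoxyphenyl]acetate, via Reformatsky reagent 13 (not isolated)
Conditions: 12, Zn dust (TMSCl-activated), THF, 40 °C; then 11, Pd2(dba)3 (cat.), XPhos (cat.), THF, 65 °C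
Reagents that add atoms: none
Why: Negishi-type arylation of the zinc ester enolate at zerovalent palladium with a bulky biaryl phosphine should couple the electron-rich, ortho-substituted bromide under conditions neutral enough for the acetal.

Step 9
Reactants: 14 ethyl 2-[3-(methoxymethoxy)-2,4,5-trimethoxyphenyl]acetate
Product: 15 2-[3-(methoxymethoxy)-2,4,5-trimethoxyphenyl]acetic acid
Conditions: LiOH, THF/H2O, rt; then 1 M HCl to pH 4, 0 °C
Reagents that add atoms: water, O
Why: Saponification of the ethyl ester by aqueous hydroxide, with cold acidification only to pH 4, should spare the MOM acetal.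

Step 10
Reactants: 15 2-[3-(methoxymethoxy)-2,4,5-trimethoxyphenyl]acetic acid; 16 (4S)-4-benzyl-1,3-oxazolidin-2-one
Product: 18 (4S)-4-benzyl-3-{2-[3-(methoxymethoxy)-2,4,5-trimethoxyphenyl]acetyl}-1,3-oxazolidin-2-one, via mixed pivalic anhydride 17 (not isolated)
Conditions: t-BuCOCl, Et3N, THF, −20 °C; then LiCl, 16, −20 °C → rt
Reagents that add atoms: none
Why: N-acylation of the oxazolidinone through the mixed pivalic anhydride (LiCl/Et3N activation) attaches the Evans auxiliary without a strong base.

Step 11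
Reactants: 18 (4S)-4-benzyl-3-{2-[3-(methoxymethoxy)-2,4,5-trimethoxyphenyl]acetyl}-1,3-oxazolidin-2-one; 4 1-(bromomethyl)-2-fluoro-4-(methoxymethoxy)benzene
Product: 20 (4S)-4-benzyl-3-{(2S)-3-[2-fluoro-4-(methoxymethoxy)phenyl]-2-[3-(methoxymethoxy)-2,4,5-trimethoxyphenyl]propanoyl}-1,3-oxazolidin-2-one, via sodium Z-enolate 19 (not isolated)
Conditions: NaN(SiMe3)2, THF, −78 °C; then 4, −78 → −40 °C
Reagents that add atoms: none
Why: Evans asymmetric alkylation, in which the chelated Z-enolate is benzylated on the face opposite the C4 benzyl group of the (4S) auxiliary, should set the 2S centre (the future C3), as in known isoflavan syntheses by this method.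

Step 12
Reactants: 20 (4S)-4-benzyl-3-{(2S)-3-[2-fluoro-4-(methoxymethoxy)phenyl]-2-[3-(methoxymethoxy)-2,4,5-trimethoxyphenyl]propanoyl}-1,3-oxazolidin-2-one
Product: 21 (2S)-3-[2-fluoro-4-(methoxymethoxy)phenyl]-2-[3-(methoxymethoxy)-2,4,5-trimethoxyphenyl]propan-1-ol
Conditions: LiBH4, MeOH (1 equiv), THF, 0 °C
Reagents that add atoms: none
Why: Reductive cleavage of the N-acyl oxazolidinone with LiBH4 should give the primary alcohol without epimerizing the α-aryl centre, and the auxiliary is recovered.

Step 13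
Reactants: 21 (2S)-3-[2-fluoro-4-(methoxymethoxy)phenyl]-2-[3-(methoxymethoxy)-2,4,5-trimethoxyphenyl]propan-1-ol
Product: 26 (3S)-7-(methoxymethoxy)-3-[3-(methoxymethoxy)-2,4,5-trimethoxyphenyl]-3,4-dihydro-2H-chromen-8-ol, via C8-lithio fluoroarene alkoxide 22 (not isolated), via aryne alkoxide 23 (not isolated), via 8-lithiochroman 24 (not isolated), via lithium aryltrimethoxyborate 25 (not isolated)
Conditions: s-BuLi (2.05 equiv), THF, −78 °C; warm to 0 °C; B(OMe)3, −78 °C → rt; then 30% aq. H2O2, 0 °C
Reagents that add atoms: hydrogen peroxide, OO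
Why: s-BuLi first forms the lithium alkoxide and then removes C8–H, the only ring hydrogen flanked by fluorine (C8a) and the methoxymethoxy group (C7); on warming LiF is lost to give the C8≡C8a aryne, the tethered alkoxide adds to C8a, and the resulting 8-lithiochroman is borylated with B(OMe)3 and oxidized to the phenol. The closest known reaction type is the anionic aryne cyclization triggered by directed ortho-metalation of a 3-haloaryl ether or anilide, with trapping of the new aryllithium by an electrophile, together with the capture of benzynes by tethered alcohols to give chromans. The pyran ring closes in a 6-exo-dig mode on the in-plane π bond of the aryne. No new stereocentre is formed, and C3 (S), whose hydrogen is not acidic under these conditions, is carried through unchanged. Regioselectivity is needed at three points: lithiation at C8 is secured by the joint acidifying effect of F and OMOM (ring B keeps only C6'–H, beside a single methoxy group); the aryne can form only between C8 and C8a because C4a bears carbon; and oxygen adds at C8a because the C4–C3–C2–O tether reaches only that carbon and because the C7 oxygen polarizes the aryne toward attack at the distal carbon, which leaves the carbanion at C8 between two oxygens. Just two equivalents of base are used so that no free alkyllithium remains to add to the aryne.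

Step 14
Reactants: 26 (3S)-7-(methoxymethoxy)-3-[3-(methoxymethoxy)-2,4,5-trimethoxyphenyl]-3,4-dihydro-2H-chromen-8-ol
Product: 27 (3S)-8-methoxy-7-(methoxymethoxy)-3-[3-(methoxymethoxy)-2,4,5-trimethoxyphenyl]-3,4-dihydro-2H-chromene
Conditions: MeI, K2CO3, DMF, rt
Reagents that add atoms: iodomethane (MeI), CI
Why: Williamson O-methylation of the only free phenol places the C8 methoxy group while both acetals and all ethers are inert.

Step 15
Reactants: 27 (3S)-8-methoxy-7-(methoxymethoxy)-3-[3-(methoxymethoxy)-2,4,5-trimethoxyphenyl]-3,4-dihydro-2H-chromene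
Product: 28 (3S)-3-(3-hydroxy-2,4,5-trimethoxyphenyl)-8-methoxy-3,4-dihydro-2H-chromen-7-ol (CNP0201239.1)
Conditions: HCl (cat.), MeOH, 40 °C
Reagents that add atoms: none
Why: Acid-catalysed acetal exchange with methanol should remove both MOM groups, while aryl methyl ethers, the chroman ether and the non-ionizable C3 centre survive.

**Compound list**
1 | 2-fluoro-4-hydroxybenzaldehyde | O=Cc1ccc(O)cc1F | starting material
2 | 2-fluoro-4-(methoxymethoxy)benzaldehyde | O=Cc1ccc(OCOC)cc1F | intermediate
3 | [2-fluoro-4-(methoxymethoxy)phenyl]methanol | OCc1ccc(OCOC)cc1F | intermediate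
4 | 1-(bromomethyl)-2-fluoro-4-(methoxymethoxy)benzene | BrCc1ccc(OCOC)cc1F | intermediate
5 | 1,2,4-trimethoxybenzene | COc1ccc(OC)c(OC)c1 | starting material
6 | 2,3,6-trimethoxyphenyllithium | [Li]c1c(OC)c(OC)ccc1OC | intermediate
7 | 2,3,6-trimethoxybenzaldehyde | O=Cc1c(OC)c(OC)ccc1OC | intermediate
8 | 3-bromo-2,5,6-trimethoxybenzaldehyde | O=Cc1c(OC)c(OC)cc(Br)c1OC | intermediate
9 | 3-bromo-2,5,6-trimethoxyphenyl formate | O=COc1c(OC)c(OC)cc(Br)c1OC | intermediate
10 | 3-bromo-2,5,6-trimethoxyphenol | Oc1c(OC)c(OC)cc(Br)c1OC | intermediate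
11 | 1-bromo-3-(methoxymethoxy)-2,4,5-trimethoxybenzene | COCOc1c(OC)c(OC)cc(Br)c1OC | intermediate
12 | ethyl bromoacetate | BrCC(=O)OCC | starting material
13 | (2-ethoxy-2-oxoethyl)zinc bromide | CCOC(=O)C[Zn]Br | intermediate
14 | ethyl 2-[3-(methoxymethoxy)-2,4,5-trimethoxyphenyl]acetate | CCOC(=O)Cc1cc(OC)c(OC)c(OCOC)c1OC | intermediate
15 | 2-[3-(methoxymethoxy)-2,4,5-trimethoxyphenyl]acetic acid | OC(=O)Cc1cc(OC)c(OC)c(OCOC)c1OC | intermediate
16 | (4S)-4-benzyl-1,3-oxazolidin-2-one | O=C1OC[C@H](Cc2ccccc2)N1 | starting material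
17 | 2-[3-(methoxymethoxy)-2,4,5-trimethoxyphenyl]acetic pivalic anhydride | CC(C)(C)C(=O)OC(=O)Cc1cc(OC)c(OC)c(OCOC)c1OC | intermediate
18 | (4S)-4-benzyl-3-{2-[3-(methoxymethoxy)-2,4,5-trimethoxyphenyl]acetyl}-1,3-oxazolidin-2-one | O=C1OC[C@H](Cc2ccccc2)N1C(=O)Cc1cc(OC)c(OC)c(OCOC)c1OC | intermediate
19 | sodium (Z)-enolate of 18 | [Na+].[O-]/C(=C\c1cc(OC)c(OC)c(OCOC)c1OC)N1[C@@H](Cc2ccccc2)COC1=O | intermediate
20 | (4S)-4-benzyl-3-{(2S)-3-[2-fluoro-4-(methoxymethoxy)phenyl]-2-[3-(methoxymethoxy)-2,4,5-trimethoxyphenyl]propanoyl}-1,3-oxazolidin-2-one | O=C1OC[C@H](Cc2ccccc2)N1C(=O)[C@@H](Cc1ccc(OCOC)cc1F)c1cc(OC)c(OC)c(OCOC)c1OC | intermediate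
21 | (2S)-3-[2-fluoro-4-(methoxymethoxy)phenyl]-2-[3-(methoxymethoxy)-2,4,5-trimethoxyphenyl]propan-1-ol | OC[C@@H](Cc1ccc(OCOC)cc1F)c1cc(OC)c(OC)c(OCOC)c1OC | intermediate
22 | lithium alkoxide of 21 lithiated at C8 (between F and OMOM) | [Li]OC[C@@H](Cc1ccc(OCOC)c([Li])c1F)c1cc(OC)c(OC)c(OCOC)c1OC | intermediate
23 | C8≡C8a aryne lithium alkoxide | [Li]OC[C@@H](CC1=CC=C(OCOC)C#C1)c1cc(OC)c(OC)c(OCOC)c1OC | intermediate
24 | (3S)-8-lithio-7-(methoxymethoxy)-3-[3-(methoxymethoxy)-2,4,5-trimethoxyphenyl]chroman | COc1cc([C@H]2COc3c(ccc(OCOC)c3[Li])C2)c(OC)c(OCOC)c1OC | intermediate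
25 | lithium trimethoxy{(3S)-7-(methoxymethoxy)-3-[3-(methoxymethoxy)-2,4,5-trimethoxyphenyl]chroman-8-yl}borate | COc1cc([C@H]2COc3c(ccc(OCOC)c3[B-](OC)(OC)OC)C2)c(OC)c(OCOC)c1OC.[Li+] | intermediate
26 | (3S)-7-(methoxymethoxy)-3-[3-(methoxymethoxy)-2,4,5-trimethoxyphenyl]-3,4-dihydro-2H-chromen-8-ol | COc1cc([C@H]2COc3c(ccc(OCOC)c3O)C2)c(OC)c(OCOC)c1OC | intermediate
27 | (3S)-8-methoxy-7-(methoxymethoxy)-3-[3-(methoxymethoxy)-2,4,5-trimethoxyphenyl]-3,4-dihydro-2H-chromene | COc1cc([C@H]2COc3c(ccc(OCOC)c3OC)C2)c(OC)c(OCOC)c1OC | intermediate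
28 | (3S)-3-(3-hydroxy-2,4,5-trimethoxyphenyl)-8-methoxy-3,4-dihydro-2H-chromen-7-ol | COc1cc([C@H]2COc3c(ccc(O)c3OC)C2)c(OC)c(O)c1OC | target

**Totals**
Total step count: 15. Longest linear sequence: 12 steps (steps 4 to 15, from 5 to 28).

**Steps most likely to fail**

1. Step 13. The ring closure by the weakly nucleophilic lithium alkoxide may be outrun by intermolecular capture of the aryne (by a second aryllithium or by leftover s-BuLi) or by proton capture, and borylation of the hindered C8–Li may be incomplete. Fallback, setting out from 21 and coming back at 27: the lithiated species is kept at −78 °C so that LiF is not lost, then quenched with B(OMe)3 and oxidized with H2O2 to give 2-fluoro-3-{(2S)-3-hydroxy-2-[3-(methoxymethoxy)-2,4,5-trimethoxyphenyl]propyl}-6-(methoxymethoxy)phenol F1. MeI/K2CO3 should methylate only the phenol to give (2S)-3-[2-fluoro-3-methoxy-4-(methoxymethoxy)phenyl]-2-[3-(methoxymethoxy)-2,4,5-trimethoxyphenyl]propan-1-ol F2. The same O1–C8a bond is then closed by intramolecular nucleophilic aromatic substitution of the potassium alkoxide on the C8a–F bond (KOtBu, DMSO, 80–110 °C), which no longer has an ortho hydrogen for elimination, to give 27.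

2. Step 11. The electron-rich benzylic bromide may ionize and self-alkylate, the arylacetyl enolate may fragment on warming, or facial control may be incomplete. Fallback, setting out from 2 and 15 and coming back at 21: Perkin condensation (Ac2O, Et3N, 100 °C) should give (2E)-3-[2-fluoro-4-(methoxymethoxy)phenyl]-2-[3-(methoxymethoxy)-2,4,5-trimethoxyphenyl]prop-2-enoic acid F3. Asymmetric hydrogenation (H2, Ru(OAc)2(BINAP), MeOH, with the ligand antipode fixed by a test run for the S acid) would give (2S)-3-[2-fluoro-4-(methoxymethoxy)phenyl]-2-[3-(methoxymethoxy)-2,4,5-trimethoxyphenyl]propanoic acid F4, and LiAlH4 in THF at 0 °C reduces it to 21.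

3. Step 8. Oxidative addition at the hindered, electron-rich C–Br bond may be slow, so that protodehalogenation and self-condensation of the zinc enolate take over. Fallback, setting out from 11 and coming back at 15: bromine–lithium exchange (n-BuLi, THF, −78 °C) gives [3-(methoxymethoxy)-2,4,5-trimethoxyphenyl]lithium F5. Opening of ethylene oxide (BF3·OEt2, −78 °C) gives 2-[3-(methoxymethoxy)-2,4,5-trimethoxyphenyl]ethan-1-ol F6, which is oxidized to 15 with TEMPO (cat.), NaClO2 and NaOCl (cat.) in pH 6.7 phosphate buffer/MeCN.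

**Further compounds**
F1 | step 13 | 2-fluoro-3-{(2S)-3-hydroxy-2-[3-(methoxymethoxy)-2,4,5-trimethoxyphenyl]propyl}-6-(methoxymethoxy)phenol | OC[C@@H](Cc1ccc(OCOC)c(O)c1F)c1cc(OC)c(OC)c(OCOC)c1OC
F2 | step 13 | (2S)-3-[2-fluoro-3-methoxy-4-(methoxymethoxy)phenyl]-2-[3-(methoxymethoxy)-2,4,5-trimethoxyphenyl]propan-1-ol | OC[C@@H](Cc1ccc(OCOC)c(OC)c1F)c1cc(OC)c(OC)c(OCOC)c1OC
F3 | step 11 | (2E)-3-[2-fluoro-4-(methoxymethoxy)phenyl]-2-[3-(methoxymethoxy)-2,4,5-trimethoxyphenyl]prop-2-enoic acid | OC(=O)/C(=C/c1ccc(OCOC)cc1F)c1cc(OC)c(OC)c(OCOC)c1OC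
F4 | step 11 | (2S)-3-[2-fluoro-4-(methoxymethoxy)phenyl]-2-[3-(methoxymethoxy)-2,4,5-trimethoxyphenyl]propanoic acid | OC(=O)[C@@H](Cc1ccc(OCOC)cc1F)c1cc(OC)c(OC)c(OCOC)c1OC
F5 | step 8 | [3-(methoxymethoxy)-2,4,5-trimethoxyphenyl]lithium | [Li]c1cc(OC)c(OC)c(OCOC)c1OC
F6 | step 8 | 2-[3-(methoxymethoxy)-2,4,5-trimethoxyphenyl]ethan-1-ol | OCCc1cc(OC)c(OC)c(OCOC)c1OC
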